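**Plan**
- Units: A is the left 2,3-dihydrobenzofuran (it carries the styryl group), B the central one, C the right one. Benzofuran numbering (O1, C2, C3, C3a, C4–C7, C7a) is used in each.
- Cuts, in retrosynthetic order: the nine O–Si bonds; C3(B)–C4(C); styryl carbon–C4(A); C2–C3 of ring A, ring B and ring C; the three benzylic ArO–CH2 bonds; the diaryl ketone C–C bond.
- Forward order: one bromobenzophenone hydrazone serves units A and C. Ring C is closed first. Ring B is closed on a small iodoaldehyde as its 3-carboxylate. Ring A is then closed on the B-benzyl ether. A Heck reaction, the union of A–B with C, and desilylation follow.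
- Enabling feature: C3(B) is a benzylic carbon inside a five-membered ring, next to C2(B) with its 4-oxyphenyl group. The carboxyl group left on C3(B) by the ring-forming insertion is a traceless radical handle, the ring keeps C2–O1 out of overlap with the radical, and the C2 aryl group dictates the face of arylation. C4(C) is meta to O1 and to the oxygen on C6, so it has no nucleophilic character and enters as C–Br. Two acceptor carbons are therefore joined reductively through a radical.
- Stereochemistry: C3(A) and C3(C) come from chiral dirhodium carboxylate-catalysed insertion of diaryl carbenes, and C2(A) and C2(C) from acid equilibration to trans. C2(B) comes from a dirhodium-catalysed insertion of an aryl diazoacetate, and C3(B) from trans-selective radical capture in the key step. The E-alkene comes from the Heck reaction.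

Key step: step 19

Abbreviations: TBS = tert-butyldimethylsilyl; TBSO = tert-butyldimethylsilyloxy. Rh2(PTAD)4 = dirhodium tetrakis[(1-adamantyl)(phthalimido)acetate]. Rh2(S-PTTL)4 = dirhodium tetrakis[N-phthaloyl-(S)-tert-leucinate].

Assumption: Rh2(S-PTTL)4 is taken to deliver the configuration drawn in step 12; if a model insertion shows the opposite sense, the equally available (R)-catalyst is used. In steps 8 and 16 the Rh2(PTAD)4 enantiomer is chosen, by a model insertion, to deliver the configurations drawn; both enantiomers are available.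

Step 1
Reactants: 1 1-bromo-3,5-dimethoxybenzene; 2 3,5-dimethoxybenzoyl chloride
Product: 3 (2-bromo-4,6-dimethoxyphenyl)(3,5-dimethoxyphenyl)methanone
Conditions: AlCl3 (1.1 equiv), CH2Cl2, 0 °C to rt
Reagents that add atoms: none
Why: Friedel–Crafts acylation, in which the acylium ion should attack the position of 1 that is para to one methoxy group and ortho to the other (next to Br), because the site between the two methoxy groups is more crowded, as is usual for 5-substituted resorcinol dimethyl ethers.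

Step 2
Reactants: 3 (2-bromo-4,6-dimethoxyphenyl)(3,5-dimethoxyphenyl)methanone
Product: 4 (2-bromo-4,6-dihydroxyphenyl)(3,5-dihydroxyphenyl)methanone
Conditions: BBr3 (6 equiv), CH2Cl2, −78 °C to rt; aqueous work-up
Reagents that add atoms: none
Why: Lewis acid cleavage of aryl methyl ethers, placed at the benzophenone stage because this is the only point of the route where no acid-labile dihydrobenzofuran or stilbene is present.

Step 3
Reactants: 4 (2-bromo-4,6-dihydroxyphenyl)(3,5-dihydroxyphenyl)methanone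
Product: 5 hydrazone of 4
Conditions: N2H4·H2O (10 equiv), AcOH (cat.), EtOH, 80 °C
Reagents that add atoms: hydrazine (used as the hydrate), NN
Why: Hydrazone condensation, assisted by the hydrogen bond of the ortho-hydroxyl group to the carbonyl oxygen and run before O-alkylation makes the ketone doubly ortho-blocked; the electron-rich ring should resist displacement of bromide.

Step 4
Reactants: 5 hydrazone of 4
Product: 6 [2-bromo-6-hydroxy-4-(TBSO)phenyl][3,5-bis(TBSO)phenyl]methanone hydrazone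
Conditions: TBSCl (3.2 equiv), imidazole, CH2Cl2/DMF, 0 °C
Reagents that add atoms: tert-butyldimethylsilyl chloride (TBSCl), CC(C)(C)[Si](C)(C)Cl
Why: Silyl ether formation, in which the three free phenols should react fast while the ortho-hydroxyl group (locked in a six-membered hydrogen bond to the imine nitrogen) and the weakly nucleophilic conjugated NH2 group are left.

Step 5
Reactants: 7 4-(tert-butyldimethylsilyloxy)benzaldehyde
Product: 8 [4-(TBSO)phenyl]methanol
Conditions: NaBH4, MeOH, 0 °C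
Reagents that add atoms: none
Why: Borohydride reduction of an aromatic aldehyde, short and cold enough for the aryl silyl ether to survive.

Step 6
Reactants: 8 [4-(TBSO)phenyl]methanol
Product: 9 4-(TBSO)benzyl bromide
Conditions: CBr4, PPh3, CH2Cl2, 0 °C
Reagents that add atoms: carbon tetrabromide, BrC(Br)(Br)Br
Why: Appel reaction, a neutral conversion of a benzylic alcohol to the bromide that avoids acid at the electron-rich benzylic position.

Step 7
Reactants: 6 [2-bromo-6-hydroxy-4-(TBSO)phenyl][3,5-bis(TBSO)phenyl]methanone hydrazone; 9 4-(TBSO)benzyl bromide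
Product: 10 [2-bromo-4-(TBSO)-6-{[4-(TBSO)benzyl]oxy}phenyl][3,5-bis(TBSO)phenyl]methanone hydrazone
Conditions: K2CO3, DMF, 0 °C to rt
Reagents that add atoms: none
Why: Williamson ether synthesis, in which the phenoxide is far more nucleophilic than the conjugated hydrazone NH2 group and the reactive benzylic bromide allows a temperature at which aryl silyl ethers persist.

Step 8
Reactants: 10 [2-bromo-4-(TBSO)-6-{[4-(TBSO)benzyl]oxy}phenyl][3,5-bis(TBSO)phenyl]methanone hydrazone
Product: 12 (2S,3R)-4-bromo-6-(TBSO)-3-[3,5-bis(TBSO)phenyl]-2-[4-(TBSO)phenyl]-2,3-dihydrobenzofuran (cis), via diaryldiazomethane 11 (not isolated)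
Conditions: MnO2, CH2Cl2, rt, filter; then Rh2(PTAD)4 (1 mol %, the enantiomer that gives the drawn configuration), CH2Cl2, 0 °C
Reagents that add atoms: none
Why: Hydrazone oxidation followed by dirhodium-catalysed intramolecular 1,5 C–H insertion of a donor/donor carbene into the activated benzylic ether C–H bond, which closes ring C as the cis isomer while the chiral carboxylate ligands fix C3 as R.

Step 9
Reactants: 12 (2S,3R)-cis unit C bromide
Product: 13 (2R,3R)-4-bromo-6-(TBSO)-3-[3,5-bis(TBSO)phenyl]-2-[4-(TBSO)phenyl]-2,3-dihydrobenzofuran (trans)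
Conditions: TFA (10 vol %), CH2Cl2, 0 °C to rt
Reagents that add atoms: none
Why: Acid-catalysed epimerisation, in which reversible heterolysis of the O1–C2 bond to a 4-silyloxybenzyl cation and reclosure should lead to the more stable trans isomer (C2 becomes R) while C3 and the acid-stable aryl silyl ethers are untouched.

Step 10
Reactants: 14 4-hydroxy-3-iodobenzaldehyde; 9 4-(TBSO)benzyl bromide
Product: 15 3-iodo-4-{[4-(TBSO)benzyl]oxy}benzaldehyde
Conditions: K2CO3, DMF, rt
Reagents that add atoms: none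
Why: Williamson ether synthesis on an acidic, unhindered phenol.

Step 11
Reactants: 15 3-iodo-4-{[4-(TBSO)benzyl]oxy}benzaldehyde; 16 tert-butyl diazoacetate
Product: 17 tert-butyl 2-diazo-2-(5-formyl-2-{[4-(TBSO)benzyl]oxy}phenyl)acetate
Conditions: Pd(PPh3)4 (5 mol %), Ag2CO3 (0.5 equiv), Et3N, toluene, rt
Reagents that add atoms: none
Why: Palladium-catalysed cross-coupling of an aryl iodide with the C–H bond of a diazoacetate with retention of the diazo group, which gives the aryl diazoacetate in one step at room temperature and leaves the aldehyde alone.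

Step 12
Reactants: 17 tert-butyl 2-diazo-2-(5-formyl-2-{[4-(TBSO)benzyl]oxy}phenyl)acetate
Product: 19 tert-butyl (2R,3R)-5-formyl-2-[4-(TBSO)phenyl]-2,3-dihydrobenzofuran-3-carboxylate (trans), via cis ester 18 (not isolated)
Conditions: Rh2(S-PTTL)4 (1 mol %), toluene, −60 °C; then DBU (0.5 equiv), rt
Reagents that add atoms: none
Why: Dirhodium-catalysed intramolecular 1,5 C–H insertion of a donor/acceptor carbene closes ring B cis and sets C2 as R under catalyst control, and DBU then epimerises C3 through the ester enolate to the trans ester without ring opening, because the C2–O1 bond lies in the plane of the enolate.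

Step 13
Reactants: 19 tert-butyl (2R,3R)-5-formyl-2-[4-(TBSO)phenyl]-2,3-dihydrobenzofuran-3-carboxylate
Product: 20 tert-butyl (2R,3R)-5-(hydroxymethyl)-2-[4-(TBSO)phenyl]-2,3-dihydrobenzofuran-3-carboxylate
Conditions: NaBH4, MeOH/THF, −10 °C
Reagents that add atoms: none
Why: Chemoselective borohydride reduction of the aldehyde in the presence of a tert-butyl ester.

Step 14
Reactants: 20 tert-butyl (2R,3R)-5-(hydroxymethyl)-2-[4-(TBSO)phenyl]-2,3-dihydrobenzofuran-3-carboxylate
Product: 21 tert-butyl (2R,3R)-5-(bromomethyl)-2-[4-(TBSO)phenyl]-2,3-dihydrobenzofuran-3-carboxylate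
Conditions: CBr4, PPh3, CH2Cl2, 0 °C
Reagents that add atoms: carbon tetrabromide, BrC(Br)(Br)Br
Why: Appel reaction under neutral conditions, so that neither ring B nor the ester is exposed to acid or base.

Step 15
Reactants: 6 [2-bromo-6-hydroxy-4-(TBSO)phenyl][3,5-bis(TBSO)phenyl]methanone hydrazone; 21 tert-butyl (2R,3R)-5-(bromomethyl)-2-[4-(TBSO)phenyl]-2,3-dihydrobenzofuran-3-carboxylate
Product: 22 [2-bromo-4-(TBSO)-6-({(2R,3R)-3-(tert-butoxycarbonyl)-2-[4-(TBSO)phenyl]-2,3-dihydrobenzofuran-5-yl}methoxy)phenyl][3,5-bis(TBSO)phenyl]methanone hydrazone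
Conditions: K2CO3, DMF, 0 °C to rt
Reagents that add atoms: none
Why: Williamson ether synthesis as in step 7; because the hydrazone is already in place the ester never meets hydrazine, and K2CO3 is too weak to deprotonate C3 of ring B.

Step 16
Reactants: 22 unit A hydrazone carrying ring B
Product: 24 tert-butyl (2R,3R)-5-{(2S,3R)-4-bromo-6-(TBSO)-3-[3,5-bis(TBSO)phenyl]-2,3-dihydrobenzofuran-2-yl}-2-[4-(TBSO)phenyl]-2,3-dihydrobenzofuran-3-carboxylate, via diaryldiazomethane 23 (not isolated)
Conditions: MnO2, CH2Cl2, rt, filter; then Rh2(PTAD)4 (1 mol %, the enantiomer that gives the drawn configuration), CH2Cl2, 0 °C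
Reagents that add atoms: none
Why: The same hydrazone oxidation and donor/donor carbene 1,5 C–H insertion as in step 8, here into the ArO–CH2 bond para to O1 of ring B, closes ring A cis with C3(A) set as R by the catalyst, the stereocentres of ring B being too remote to interfere.

Step 17
Reactants: 24 cis-A/trans-B tert-butyl ester
Product: 25 (2R,3R)-5-{(2R,3R)-4-bromo-6-(TBSO)-3-[3,5-bis(TBSO)phenyl]-2,3-dihydrobenzofuran-2-yl}-2-[4-(TBSO)phenyl]-2,3-dihydrobenzofuran-3-carboxylic acid
Conditions: TFA/CH2Cl2 (1:4), argon purge, 0 °C to rt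
Reagents that add atoms: none
Why: One acid treatment does two jobs, namely acidolysis of the tert-butyl ester (loss of isobutene) and epimerisation of C2(A) to R through the ring-opened 4-alkoxybenzyl cation, while ring B, already the trans isomer, can only reclose to itself.

Step 18
Reactants: 25 bromo acid; 26 4-(tert-butyldimethylsilyloxy)styrene
Product: 27 (2R,3R)-5-{(2R,3R)-6-(TBSO)-3-[3,5-bis(TBSO)phenyl]-4-[(E)-4-(TBSO)styryl]-2,3-dihydrobenzofuran-2-yl}-2-[4-(TBSO)phenyl]-2,3-dihydrobenzofuran-3-carboxylic acid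
Conditions: Pd2(dba)3 (5 mol %), P(t-Bu)3 (12 mol %), Cy2NMe (4 equiv), 1,4-dioxane, 80 °C
Reagents that add atoms: none
Why: Mizoroki–Heck reaction with a bulky electron-rich phosphine suited to hindered electron-rich aryl bromides, giving the E-stilbene by syn insertion and syn beta-hydride elimination; it is placed after the last acid step and tolerates the carboxylate.

Step 19
Reactants: 27 styryl acid (units A and B); 13 unit C bromide
Product: 29 nona-TBS ether of the target, via N-acyloxyphthalimide 28 (not isolated)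
Conditions: N-hydroxyphthalimide, DIC, CH2Cl2, 0 °C to rt, concentrate; then 13 (1.0 equiv), NiBr2·diglyme (20 mol %), 4,4'-di-tert-butyl-2,2'-bipyridine (20 mol %), Zn dust (2.5 equiv), NaI (0.5 equiv), DMA, 25–35 °C, dark
Reagents that add atoms: N-hydroxyphthalimide, O=C1c2ccccc2C(=O)N1O (its atoms stay only in 28)
Why: Nickel-catalysed decarboxylative cross-electrophile arylation of a redox-active ester: zerovalent nickel inserts into the C4–Br bond of 13, a low-valent nickel species turned over by zinc transfers one electron to 28, and N–O cleavage with loss of CO2 leaves the planar benzylic radical at C3(B), which is captured by the aryl nickel bromide and released by reductive elimination from trivalent nickel. The closest known reaction type is the coupling of secondary N-acyloxyphthalimides, benzylic ones included, with aryl halides under nickel/bipyridine catalysis with a metal reductant. No ring is closed. The only new stereocentre, C3(B), is controlled by the neighbouring C2(B): its 4-silyloxyphenyl group shields one face of the five-membered ring, so nickel and then the aryl group should end up anti to it (trans, 3R) whatever the configuration of the acid was. The step needs the radical to couple faster than it fragments or loses H-2: the ring holds C2–O1 close to the nodal plane of the radical orbital (no beta-scission to a phenoxyl radical), reductive elimination from trivalent nickel should outrun beta-hydride loss to the benzofuran, 13 offers the only carbon–halogen bond, and the absence of light and of base spares the E-stilbene, the silyl ethers and C2(B). Both carbons are acceptor sites (C4(C) is meta to O1 and to the C6 oxygen, C3(B) is an ortho-oxybenzylic carbon), which is why a reductive radical union is used instead of a polar one.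

Step 20
Reactants: 29 nona-TBS ether of the target
Product: 30 target CNP0184803.1, all six stereocentres R, E-alkene
Conditions: Et3N·3HF (excess), THF, rt, argon
Reagents that add atoms: none
Why: Fluoride-mediated cleavage of aryl silyl ethers under nearly neutral conditions, which avoids both the acid-induced cyclisation of the styryl-dihydrobenzofuran motif and base-induced quinone methide chemistry.

**Compound list**
1 | 1-bromo-3,5-dimethoxybenzene | COc1cc(Br)cc(OC)c1 | starting material
2 | 3,5-dimethoxybenzoyl chloride | COc1cc(cc(OC)c1)C(=O)Cl | starting material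
3 | (2-bromo-4,6-dimethoxyphenyl)(3,5-dimethoxyphenyl)methanone | COc1cc(OC)cc(c1)C(=O)c1c(Br)cc(OC)cc1OC | intermediate
4 | (2-bromo-4,6-dihydroxyphenyl)(3,5-dihydroxyphenyl)methanone | Oc1cc(O)cc(c1)C(=O)c1c(Br)cc(O)cc1O | intermediate
5 | hydrazone of 4 | NN=C(c1cc(O)cc(O)c1)c1c(Br)cc(O)cc1O | intermediate
6 | [2-bromo-6-hydroxy-4-(TBSO)phenyl][3,5-bis(TBSO)phenyl]methanone hydrazone | NN=C(c1cc(O[Si](C)(C)C(C)(C)C)cc(O[Si](C)(C)C(C)(C)C)c1)c1c(Br)cc(O[Si](C)(C)C(C)(C)C)cc1O | intermediate
7 | 4-(tert-butyldimethylsilyloxy)benzaldehyde | O=Cc1ccc(O[Si](C)(C)C(C)(C)C)cc1 | starting material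
8 | [4-(TBSO)phenyl]methanol | OCc1ccc(O[Si](C)(C)C(C)(C)C)cc1 | intermediate
9 | 4-(TBSO)benzyl bromide | BrCc1ccc(O[Si](C)(C)C(C)(C)C)cc1 | intermediate
10 | [2-bromo-4-(TBSO)-6-{[4-(TBSO)benzyl]oxy}phenyl][3,5-bis(TBSO)phenyl]methanone hydrazone | NN=C(c1cc(O[Si](C)(C)C(C)(C)C)cc(O[Si](C)(C)C(C)(C)C)c1)c1c(Br)cc(O[Si](C)(C)C(C)(C)C)cc1OCc1ccc(O[Si](C)(C)C(C)(C)C)cc1 | intermediate
11 | diaryldiazomethane from 10 | [N-]=[N+]=C(c1cc(O[Si](C)(C)C(C)(C)C)cc(O[Si](C)(C)C(C)(C)C)c1)c1c(Br)cc(O[Si](C)(C)C(C)(C)C)cc1OCc1ccc(O[Si](C)(C)C(C)(C)C)cc1 | intermediate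
12 | (2S,3R)-4-bromo-6-(TBSO)-3-[3,5-bis(TBSO)phenyl]-2-[4-(TBSO)phenyl]-2,3-dihydrobenzofuran (cis) | Brc1cc(O[Si](C)(C)C(C)(C)C)cc2c1[C@@H](c1cc(O[Si](C)(C)C(C)(C)C)cc(O[Si](C)(C)C(C)(C)C)c1)[C@@H](c1ccc(O[Si](C)(C)C(C)(C)C)cc1)O2 | intermediate
13 | (2R,3R)-4-bromo-6-(TBSO)-3-[3,5-bis(TBSO)phenyl]-2-[4-(TBSO)phenyl]-2,3-dihydrobenzofuran (trans, unit C) | Brc1cc(O[Si](C)(C)C(C)(C)C)cc2c1[C@@H](c1cc(O[Si](C)(C)C(C)(C)C)cc(O[Si](C)(C)C(C)(C)C)c1)[C@H](c1ccc(O[Si](C)(C)C(C)(C)C)cc1)O2 | intermediate
14 | 4-hydroxy-3-iodobenzaldehyde | O=Cc1ccc(O)c(I)c1 | starting material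
15 | 3-iodo-4-{[4-(TBSO)benzyl]oxy}benzaldehyde | O=Cc1ccc(OCc2ccc(O[Si](C)(C)C(C)(C)C)cc2)c(I)c1 | intermediate
16 | tert-butyl diazoacetate | [N-]=[N+]=CC(=O)OC(C)(C)C | starting material
17 | tert-butyl 2-diazo-2-(5-formyl-2-{[4-(TBSO)benzyl]oxy}phenyl)acetate | O=Cc1ccc(OCc2ccc(O[Si](C)(C)C(C)(C)C)cc2)c(c1)C(=[N+]=[N-])C(=O)OC(C)(C)C | intermediate
18 | tert-butyl (2R,3S)-5-formyl-2-[4-(TBSO)phenyl]-2,3-dihydrobenzofuran-3-carboxylate (cis) | O=Cc1ccc2c(c1)[C@H](C(=O)OC(C)(C)C)[C@H](c1ccc(O[Si](C)(C)C(C)(C)C)cc1)O2 | intermediate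
19 | tert-butyl (2R,3R)-5-formyl-2-[4-(TBSO)phenyl]-2,3-dihydrobenzofuran-3-carboxylate (trans) | O=Cc1ccc2c(c1)[C@@H](C(=O)OC(C)(C)C)[C@H](c1ccc(O[Si](C)(C)C(C)(C)C)cc1)O2 | intermediate
20 | tert-butyl (2R,3R)-5-(hydroxymethyl)-2-[4-(TBSO)phenyl]-2,3-dihydrobenzofuran-3-carboxylate | OCc1ccc2c(c1)[C@@H](C(=O)OC(C)(C)C)[C@H](c1ccc(O[Si](C)(C)C(C)(C)C)cc1)O2 | intermediate
21 | tert-butyl (2R,3R)-5-(bromomethyl)-2-[4-(TBSO)phenyl]-2,3-dihydrobenzofuran-3-carboxylate | BrCc1ccc2c(c1)[C@@H](C(=O)OC(C)(C)C)[C@H](c1ccc(O[Si](C)(C)C(C)(C)C)cc1)O2 | intermediate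
22 | hydrazone 6 O-alkylated by 21 | NN=C(c1cc(O[Si](C)(C)C(C)(C)C)cc(O[Si](C)(C)C(C)(C)C)c1)c1c(Br)cc(O[Si](C)(C)C(C)(C)C)cc1OCc1ccc2c(c1)[C@@H](C(=O)OC(C)(C)C)[C@H](c1ccc(O[Si](C)(C)C(C)(C)C)cc1)O2 | intermediate
23 | diaryldiazomethane from 22 | [N-]=[N+]=C(c1cc(O[Si](C)(C)C(C)(C)C)cc(O[Si](C)(C)C(C)(C)C)c1)c1c(Br)cc(O[Si](C)(C)C(C)(C)C)cc1OCc1ccc2c(c1)[C@@H](C(=O)OC(C)(C)C)[C@H](c1ccc(O[Si](C)(C)C(C)(C)C)cc1)O2 | intermediate
24 | tert-butyl ester with ring A cis (2S,3R) and ring B trans (2R,3R), C4(A)–Br | Brc1cc(O[Si](C)(C)C(C)(C)C)cc2c1[C@@H](c1cc(O[Si](C)(C)C(C)(C)C)cc(O[Si](C)(C)C(C)(C)C)c1)[C@@H](c1ccc3c(c1)[C@@H](C(=O)OC(C)(C)C)[C@H](c1ccc(O[Si](C)(C)C(C)(C)C)cc1)O3)O2 | intermediate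
25 | carboxylic acid with rings A and B both trans (2R,3R), C4(A)–Br | Brc1cc(O[Si](C)(C)C(C)(C)C)cc2c1[C@@H](c1cc(O[Si](C)(C)C(C)(C)C)cc(O[Si](C)(C)C(C)(C)C)c1)[C@H](c1ccc3c(c1)[C@@H](C(=O)O)[C@H](c1ccc(O[Si](C)(C)C(C)(C)C)cc1)O3)O2 | intermediate
26 | 4-(tert-butyldimethylsilyloxy)styrene | C=Cc1ccc(O[Si](C)(C)C(C)(C)C)cc1 | starting material
27 | acid 25 with (E)-4-(TBSO)styryl in place of Br | CC(C)(C)[Si](C)(C)Oc1ccc(/C=C/c2cc(O[Si](C)(C)C(C)(C)C)cc3c2[C@@H](c2cc(O[Si](C)(C)C(C)(C)C)cc(O[Si](C)(C)C(C)(C)C)c2)[C@H](c2ccc4c(c2)[C@@H](C(=O)O)[C@H](c2ccc(O[Si](C)(C)C(C)(C)C)cc2)O4)O3)cc1 | intermediate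
28 | N-acyloxyphthalimide of 27 | CC(C)(C)[Si](C)(C)Oc1ccc(/C=C/c2cc(O[Si](C)(C)C(C)(C)C)cc3c2[C@@H](c2cc(O[Si](C)(C)C(C)(C)C)cc(O[Si](C)(C)C(C)(C)C)c2)[C@H](c2ccc4c(c2)[C@@H](C(=O)ON2C(=O)c5ccccc5C2=O)[C@H](c2ccc(O[Si](C)(C)C(C)(C)C)cc2)O4)O3)cc1 | intermediate
29 | nona-TBS ether of the target | CC(C)(C)[Si](C)(C)Oc1ccc(/C=C/c2cc(O[Si](C)(C)C(C)(C)C)cc3c2[C@@H](c2cc(O[Si](C)(C)C(C)(C)C)cc(O[Si](C)(C)C(C)(C)C)c2)[C@H](c2ccc4c(c2)[C@@H](c2cc(O[Si](C)(C)C(C)(C)C)cc5c2[C@@H](c2cc(O[Si](C)(C)C(C)(C)C)cc(O[Si](C)(C)C(C)(C)C)c2)[C@H](c2ccc(O[Si](C)(C)C(C)(C)C)cc2)O5)[C@H](c2ccc(O[Si](C)(C)C(C)(C)C)cc2)O4)O3)cc1 | intermediate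
30 | CNP0184803.1 | Oc1ccc(/C=C/c2cc(O)cc3c2[C@@H](c2cc(O)cc(O)c2)[C@H](c2ccc4c(c2)[C@@H](c2cc(O)cc5c2[C@@H](c2cc(O)cc(O)c2)[C@H](c2ccc(O)cc2)O5)[C@H](c2ccc(O)cc2)O4)O3)cc1 | target

**Total step count:** 20.

**Longest linear sequence:** 13 steps (steps 5, 6 and 10–20).

**Steps most likely to fail**

1. Step 19. Capture of the hindered secondary benzylic radical by the ortho-substituted aryl nickel species may be slower than radical dimerisation, hydrogen abstraction, or beta-hydride loss with aromatisation of ring B.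
   - The fallback sets out from 27 (activated as 28 exactly as in step 19) and from 13, and comes back at 29.
   - Copper-catalysed decarboxylative borylation of 28 (Cu(acac)2, B2pin2, LiOH·H2O, MgCl2, dioxane/DMF) should give, again anti to the C2 aryl group, the trans pinacol boronic ester F1.
   - Bromide 13 is turned with t-BuLi (THF, −78 °C) into the aryllithium F2, which adds to the boron atom of F1 to give the lithium boronate F3.
   - NBS at −78 °C should attack C7 of unit C (para to boron and ortho to both ring oxygens). This triggers the 1,2-shift of C3(B) from boron to C4(C) with retention, and loss of the bromoborane restores the arene and gives 29.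

2. Step 17. The acid may cause partial desilylation, loss of H-3 from the ring-opened cations, tert-butylation of the electron-rich rings, or incomplete epimerisation.
   - The fallback sets out from 24 and comes back at 25, and replaces the cationic epimerisation with a radical one.
   - Reversible abstraction of the weak C2(A)–H bond by a thiyl radical (triisopropylsilanethiol, AIBN, PhCF3, 80 °C) should equilibrate ring A to the all-trans tert-butyl ester F4.
   - The ester of F4 is then cleaved without protic acid (TMSOTf, 2,6-lutidine, CH2Cl2, 0 °C; aqueous work-up) to give 25.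

3. Step 18. Oxidative addition into the bromide flanked by C3a, or insertion of the styrene, may be too slow, so that hydrodebromination or silyl migration to the carboxylate takes over.
   - The fallback sets out from 25 and 26 and comes back at 27.
   - Cross metathesis of 26 with vinylboronic acid pinacol ester (second-generation Grubbs catalyst, CH2Cl2, 40 °C) gives the (E)-styrylboronic ester F5.
   - F5 is joined to 25 by a Suzuki–Miyaura coupling (Pd(dppf)Cl2, K3PO4, THF/H2O, 50 °C), in which the alkene geometry is fixed before the coupling.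

**Further compounds**
F1 | step 19 | pinacol boronic ester, acid 27 with B(pin) in place of CO2H at C3(B), (2R,3R) trans | CC(C)(C)[Si](C)(C)Oc1ccc(/C=C/c2cc(O[Si](C)(C)C(C)(C)C)cc3c2[C@@H](c2cc(O[Si](C)(C)C(C)(C)C)cc(O[Si](C)(C)C(C)(C)C)c2)[C@H](c2ccc4c(c2)[C@@H](B2OC(C)(C)C(C)(C)O2)[C@H](c2ccc(O[Si](C)(C)C(C)(C)C)cc2)O4)O3)cc1
F2 | step 19 | aryllithium from 13 (Li at C4 of unit C) | [Li]c1cc(O[Si](C)(C)C(C)(C)C)cc2c1[C@@H](c1cc(O[Si](C)(C)C(C)(C)C)cc(O[Si](C)(C)C(C)(C)C)c1)[C@H](c1ccc(O[Si](C)(C)C(C)(C)C)cc1)O2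
F3 | step 19 | lithium boronate from F1 and F2 | [Li+].CC(C)(C)[Si](C)(C)Oc1ccc(/C=C/c2cc(O[Si](C)(C)C(C)(C)C)cc3c2[C@@H](c2cc(O[Si](C)(C)C(C)(C)C)cc(O[Si](C)(C)C(C)(C)C)c2)[C@H](c2ccc4c(c2)[C@@H]([B-]2(OC(C)(C)C(C)(C)O2)c2cc(O[Si](C)(C)C(C)(C)C)cc5c2[C@@H](c2cc(O[Si](C)(C)C(C)(C)C)cc(O[Si](C)(C)C(C)(C)C)c2)[C@H](c2ccc(O[Si](C)(C)C(C)(C)C)cc2)O5)[C@H](c2ccc(O[Si](C)(C)C(C)(C)C)cc2)O4)O3)cc1
F4 | step 17 | all-trans tert-butyl ester (24 with C2(A) inverted to R) | Brc1cc(O[Si](C)(C)C(C)(C)C)cc2c1[C@@H](c1cc(O[Si](C)(C)C(C)(C)C)cc(O[Si](C)(C)C(C)(C)C)c1)[C@H](c1ccc3c(c1)[C@@H](C(=O)OC(C)(C)C)[C@H](c1ccc(O[Si](C)(C)C(C)(C)C)cc1)O3)O2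
F5 | step 18 | (E)-2-[4-(TBSO)phenyl]ethenylboronic acid pinacol ester | CC(C)(C)[Si](C)(C)Oc1ccc(/C=C/B2OC(C)(C)C(C)(C)O2)cc1
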